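The spring run, with twice the X of the summer run and the same Z, holds 0.1497 M of E at 4.7 min from 0.150 M of Z, but the summer run holds 0.0999 M at that time. Z is the limiting reagent on paper in the summer run, yet we keep the books on X.

| flask | Z | X | time |
|---|---|---|---|
| summer | 0.150 M | 0.180 M |  |
| autumn | 0.0600 M | 0.0900 M |  |
| spring | 0.150 M | 0.360 M |  |
| midnight | 0.220 M | 0.180 M |  |
| dawn | 0.150 M | 0.180 M | 12 min |

| summer run: time / min | summer run: [E] / M | autumn run: time / min | autumn run: [E] / M | spring run: time / min | spring run: [E] / M | midnight run: time / min | midnight run: [E] / M |
|---|---|---|---|---|---|---|---|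
| 0.19 | 0.0310 | 0.19 | 0.0036 | 0.19 | 0.0875 | 0.19 | 0.0380 |
| 0.42 | 0.0505 | 0.42 | 0.0100 | 0.42 | 0.1195 | 0.42 | 0.0614 |
| 0.94 | 0.0715 | 0.94 | 0.0171 | 0.94 | 0.1431 | 0.94 | 0.0884 |
| 2.1 | 0.0908 | 2.1 | 0.0254 | 2.1 | 0.1473 | 2.1 | 0.1054 |
| 4.7 | 0.0999 | 4.7 | 0.0294 | 4.7 | 0.1497 | 4.7 | 0.1156 |

(readings scatter by 0.001 M)

1. the power of [X] that the first rate follows, about the charge of the summer run; measure it at two percent of Z made into E
2. the power of [Z] that the first rate follows, about the charge of the summer run; measure it at two percent of Z made into E (one fixed amount of E, the same in the runs compared)
3. the autumn run starts with 0.0900 M less of Z and of X than the summer run, and with no E. Compared where both hold the same amount of Z, once fifteen percent of what the autumn run was charged with has turned into E, is the autumn run faster, slower or alike (within a tenth)?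
4. E in the dawn run at 12 min, as a share of the Z charged

- Overall: Z + X -> E.
- Constant volume, constant temperature.
- Readings of a species count what is bound in complexes too.
- An order is taken over about fifteen percent of the charge, up and down.

The summer run was charged with 0.180 M of X. The first entry is E, one X each, 0.0999 M by 4.7 min. On paper that leaves 0.0801 M of X beside 0.0501 M of Z. Still, E grows at 0.00350 M min⁻¹ over the last interval, against 0.163 M min⁻¹ over the first. So a second entry is needed: X that leaves by another road.

To price it we need the rate law. Spring's first reading against summer's reads a power of about 1.92 in [X], and midnight's against summer's reads 0.532 in [Z]. We take the square of [X] and, roughly, the first power of [Z] for the late rate.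

The rate divided by [Z] then follows [X] squared. Between the last two intervals of the summer run it falls by a factor of 3.77, over 1.88 min between their middles. We call 0.353 min⁻¹ the fade rate, the share of X that goes per minute late in a run, so one X lifetime is 2.83 min.

The rate then falls as the exponential of twice the fade rate, which prices the third entry, the tail after the last reading, at 0.00173 M. The dawn run repeats the summer charge, and its 12 min count 4.24 lifetimes, with nearly all of that tail in by then. The books close at 0.102 M of E, which is 67.8% of the Z, with 0.0784 M of X not in E.

The autumn run at 0.42 min and the summer run at 4.7 min hold nearly the same Z and paper X, 0.0500 M and 0.0800 M. Autumn's next interval gives 0.0137 M min⁻¹, so we call autumn faster than summer's 0.00350 M min⁻¹, which has had 4.28 min more of fading.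

The forecast, holding that “the fall follows time, not product”, gave 2 for [X], 0.8 for [Z], faster, and 69.5% for the dawn run, above our 67.8%.

The flask gives 2.0 for [X], 0.68 for [Z], faster, and 67.9% for the dawn run.

    Z + X → E (1.230 M⁻¹ min⁻¹)
    Z + 2 X → E + X (87.00 M⁻² min⁻¹)
    X → Zo (0.2760 min⁻¹)
    2 Z ⇌ Z2, settled at all times (7.470 M⁻¹)

In the summer run, Z + 2 X -> E + X and Z + X -> E made E, bringing E to half of the Z by 0.990 min, and X -> Zo drew on the same X from the start. After that E crept towards the dawn run's 67.9%, against our 67.8% from the fade rate. Laid on the midnight run's last two readings, the fade rate puts E at half of that run's Z at 2.77 min; the midnight run gets there at 2.87 min.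

All runs come from a simulation with made-up constants, noise included.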